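Ring B is built last, by a carbene-catalysed dearomatizing hydroacylation of a benzofuran; the route runs from 2-methylcyclohex-2-en-1-one in 15 linear steps.

Atoms carry aristolane numbers (C1–C11). Everything rests on the C9–C10 bond, which joins the C9 ketone to the fully substituted, aryloxy-bearing C10 in ring B (the cyclopropane-fused cyclohexanedione). The C9(=O)–C10(OAr)–C1(H)Ar array of the cis-fused dihydrobenzofuran is read as the hydroacylation adduct of a benzofuran: a carbene-catalysed dearomatizing hydroacylation adds a C9 aldehyde across C10=C1, closing ring B and setting C10 and C1 in one operation. Its precursor is a flat tetrahydrodibenzofuran chalcone whose quaternary C5 carries a cis-cyclopropane with a CH2CHO arm; C4–C7 are set earlier by conjugate addition/alkylation and a lactone-tethered carbenoid cyclopropanation.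

Key step: step 14

Remark: C1 = benzylic CH, C2/C3 = CH2, C4 = CHMe, C5 = CMe, C6/C7 = cyclopropane CH, C8/C9 = carbonyl carbons, C10 = O-bearing carbon, C11 = CMe2; it is assumed that the 2′-hydroxychalcone, held as its phenoxide under basic conditions, does not close to the flavanone.

Step 1
Reactants: 1 2-methylcyclohex-2-en-1-one; 2 3-bromo-2-methylprop-1-ene
Product: 4 (2S,3R)-2,3-dimethyl-2-(2-methylprop-2-en-1-yl)cyclohexan-1-one, via aluminium enolate 3 (not isolated)
Conditions: Me3Al (1.4 equiv), Cu(OTf)2 (2 mol%), binaphthol-derived N,N-bis(1-phenylethyl)phosphoramidite (4 mol%, diastereomer with axis and both centres of like configuration; the ligand enantiomer that gives the 3R centre is used), Et2O, −30 °C; then MeLi (1.4 equiv), THF/DMPU, 2 (2 equiv), −30 °C to rt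
Reagents that add atoms: trimethylaluminium, C[Al](C)C
Why: Tandem copper-catalysed asymmetric conjugate addition–enolate alkylation: the ligand sets C4, and the regiodefined enolate (activated as its lithium ate complex) is alkylated anti to the new C4 methyl, which should place the C4 and C5 methyls cis.

Step 2
Reactants: 4 (2S,3R)-2,3-dimethyl-2-(2-methylprop-2-en-1-yl)cyclohexan-1-one
Product: 5 (2R,3R)-2,3-dimethyl-2-(2-methylprop-1-en-1-yl)cyclohexan-1-one
Conditions: p-TsOH·H2O (10 mol%), toluene, 80 °C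
Reagents that add atoms: none
Why: Acid-catalysed alkene isomerization through the tertiary C11 cation should move the double bond into the trisubstituted C6=C11 position; C5 is quaternary, so no stereocentre is touched.

Step 3
Reactants: 5 (2R,3R)-2,3-dimethyl-2-(2-methylprop-1-en-1-yl)cyclohexan-1-one
Product: 6 (1S,2R,3R)-2,3-dimethyl-2-(2-methylprop-1-en-1-yl)cyclohexan-1-ol
Conditions: NaBH4, MeOH, 0 °C to rt
Reagents that add atoms: none
Why: Borohydride reduction with axial hydride delivery on the face opposite the axial C5 methyl should give the equatorial C10 alcohol, trans to the alkenyl group, which is also the more stable epimer.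

Step 4
Reactants: 6 (1S,2R,3R)-2,3-dimethyl-2-(2-methylprop-1-en-1-yl)cyclohexan-1-ol
Product: 8 (1S,2R,3R)-2,3-dimethyl-2-(2-methylprop-1-en-1-yl)cyclohexyl 2-diazoacetate, via tosylhydrazone ester 7 (not isolated)
Conditions: TsNHN=CHCOCl (1.5 equiv), PhNMe2, CH2Cl2, 0 °C; then Et3N, 0 °C to rt
Reagents that add atoms: 2-[2-(4-methylphenyl)sulfonylhydrazinylidene]acetyl chloride, Cc1ccc(cc1)S(=O)(=O)NN=CC(Cl)=O
Why: O-acylation followed by base-induced loss of p-toluenesulfinate (Bamford–Stevens-type diazoacetate synthesis) installs the carbenoid precursor on the C10 oxygen without touching a stereocentre.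

Step 5
Reactants: 8 (1S,2R,3R)-2,3-dimethyl-2-(2-methylprop-1-en-1-yl)cyclohexyl 2-diazoacetate
Product: 9 tricyclic lactone 9-oxa-aristolan-8-one (4R,5R,6S,7R,10S)
Conditions: Rh2(5R-MEPY)4 (1 mol%; the catalyst enantiomer that matches the substrate preference is used), CH2Cl2, 40 °C, slow addition of 8
Reagents that add atoms: none
Why: Intramolecular rhodium-carbenoid cyclopropanation of a homoallylic diazoacetate: the six-membered tether forces a cis-cyclopropane, and in the trans-fused chair-like transition state the carbenoid should reach the C6=C11 face anti to the axial C5 methyl, which sets C6 and C7 (the carboxamidate catalyst also disfavours C–H insertion).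

Step 6
Reactants: 9 tricyclic lactone 9-oxa-aristolan-8-one
Product: 10 lactol 9-oxa-aristolan-8-ol (mixture at C8)
Conditions: iBu2AlH (1.1 equiv), CH2Cl2, −78 °C
Reagents that add atoms: none
Why: Partial reduction of a lactone at low temperature stops at the lactol because the tetrahedral aluminate is stable until work-up.

Step 7
Reactants: 10 lactol 9-oxa-aristolan-8-ol
Product: 11 (1S,2R,3R)-2-[(1S,3S)-3-(2-methoxyethenyl)-2,2-dimethylcyclopropyl]-2,3-dimethylcyclohexan-1-ol (E/Z mixture)
Conditions: (MeOCH2)PPh3Cl (3.5 equiv), KN(SiMe3)2 (3.3 equiv), THF, 0 °C; then 10, 0 °C to rt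
Reagents that add atoms: (methoxymethyl)triphenylphosphonium chloride, COC[P+](c1ccccc1)(c1ccccc1)c1ccccc1.[Cl-]
Why: Wittig methoxymethylenation of the ring-opened hydroxy aldehyde adds C9 as an enol ether (one-carbon homologation); the olefination should outrun epimerization at C7.

Step 8
Reactants: 11 (1S,2R,3R)-2-[(1S,3S)-3-(2-methoxyethenyl)-2,2-dimethylcyclopropyl]-2,3-dimethylcyclohexan-1-ol
Product: 12 (1S,2R,3R)-2-{(1S,3R)-3-[(1,3-dithian-2-yl)methyl]-2,2-dimethylcyclopropyl}-2,3-dimethylcyclohexan-1-ol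
Conditions: HS(CH2)3SH (1.5 equiv), BF3·OEt2, CH2Cl2, −20 °C
Reagents that add atoms: propane-1,3-dithiol, SCCCS
Why: Protonation of the enol ether at C8 gives the C9 oxocarbenium ion, which the dithiol traps as the acid-stable 1,3-dithiane (thioacetalization); both enol ether isomers converge.

Step 9
Reactants: 12 (1S,2R,3R)-2-{(1S,3R)-3-[(1,3-dithian-2-yl)methyl]-2,2-dimethylcyclopropyl}-2,3-dimethylcyclohexan-1-ol
Product: 13 (2R,3R)-2-{(1S,3R)-3-[(1,3-dithian-2-yl)methyl]-2,2-dimethylcyclopropyl}-2,3-dimethylcyclohexan-1-one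
Conditions: SO3·pyridine, DMSO, iPr2NEt, CH2Cl2, 0 °C to rt
Reagents that add atoms: none
Why: Parikh–Doering (activated DMSO) oxidation returns the C10 ketone and should leave the thioacetal unoxidized.

Step 10
Reactants: 13 (2R,3R)-2-{(1S,3R)-3-[(1,3-dithian-2-yl)methyl]-2,2-dimethylcyclopropyl}-2,3-dimethylcyclohexan-1-one
Product: 15 (2R,3R)-6-chloro-2-{(1S,3R)-3-[(1,3-dithian-2-yl)methyl]-2,2-dimethylcyclopropyl}-2,3-dimethylcyclohexan-1-one (C1 epimers), via lithium enolate 14 (not isolated)
Conditions: LiN(iPr)2 (1.1 equiv), THF, −78 °C; then TsCl (1.2 equiv), −78 to 0 °C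
Reagents that add atoms: 4-methylbenzenesulfonyl chloride, Cc1ccc(cc1)S(Cl)(=O)=O
Why: Enolization is possible only toward C1 (C5 is quaternary), and chlorine transfer from TsCl to the lithium enolate gives the α-chloro ketone without an oxidant that would attack sulfur.

Step 11
Reactants: 15 α-chloro ketone; 16 1-(2,6-dihydroxy-4-methoxyphenyl)ethan-1-one
Product: 17 1-[(3R,4R)-4-{(1S,3R)-3-[(1,3-dithian-2-yl)methyl]-2,2-dimethylcyclopropyl}-7-hydroxy-9-methoxy-3,4-dimethyl-1,2,3,4-tetrahydrodibenzo[b,d]furan-6-yl]ethan-1-one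
Conditions: 16 (1.5 equiv), TiCl4 (1.1 equiv), CF3CH2OH, 70 °C
Reagents that add atoms: none
Why: TiCl4-promoted one-pot benzofuran synthesis from a phenol and an α-halo ketone: ortho Friedel–Crafts alkylation by C1 at the only free position next to a phenol OH, then cyclodehydration of that OH onto the C10 ketone; the symmetry of 16 leaves one regiochemical outcome (aryl on C1, oxygen on C10).

Step 12
Reactants: 17 benzofuran methyl ketone; 18 4-methoxybenzaldehyde
Product: 19 (E)-1-[(3R,4R)-4-{(1S,3R)-3-[(1,3-dithian-2-yl)methyl]-2,2-dimethylcyclopropyl}-7-hydroxy-9-methoxy-3,4-dimethyl-1,2,3,4-tetrahydrodibenzo[b,d]furan-6-yl]-3-(4-methoxyphenyl)prop-2-en-1-one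
Conditions: 18 (1.5 equiv), KOH (50% aq.), EtOH, rt; acidic work-up
Reagents that add atoms: none
Why: Claisen–Schmidt aldol condensation of the only enolizable ketone with the non-enolizable aldehyde should give the E-chalcone by E1cB dehydration; the dithiane keeps C9 out of the reaction.

Step 13
Reactants: 19 chalcone dithiane
Product: 20 2-[(1R,3S)-3-{(3R,4R)-7-hydroxy-9-methoxy-6-[(E)-3-(4-methoxyphenyl)prop-2-enoyl]-3,4-dimethyl-1,2,3,4-tetrahydrodibenzo[b,d]furan-4-yl}-2,2-dimethylcyclopropyl]acetaldehyde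
Conditions: MeI (excess), CaCO3, MeCN/H2O (4:1), 45 °C
Reagents that add atoms: water, O
Why: Alkylative dithiane hydrolysis (S-methylation, then water attack on the thionium ion) should release the C9 aldehyde under near-neutral, non-oxidizing conditions and frees no thiol that could add to the chalcone.

Step 14
Reactants: 20 chalcone aldehyde
Product: 21 pentacyclic C9 ketone (1R,4R,5R,6S,7R,10S), the 8-deoxo analogue of the target
Conditions: 2-mesityl-6,7-dihydro-5H-pyrrolo[2,1-c][1,2,4]triazol-2-ium chloride (20 mol%), DBU (1.4 equiv), 1,4-dioxane (0.01 M), 90 °C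
Reagents that add atoms: none
Why: The carbene adds to the C9 aldehyde to give the Breslow intermediate, whose nucleophilic C9 and O–H add across the benzofuran C10=C1 bond in a concerted, asynchronous ene-type transition state (C9–C10 bond formation with proton delivery to C1), after which the carbene is expelled and C9=O is restored. The closest known reaction type is the carbene-catalysed intramolecular dearomatizing hydroacylation of benzofurans (and of enol ethers), so far shown with aryl aldehydes. Ring B closes in the 6-exo-trig mode, C10=C1 lying outside the new ring. C10 is set by the tether: the cis-cyclopropane arm on C5 reaches C10 only from the face that carries the C5–C6 bond, in the half-chair with this bond pseudoaxial and anti to the C4 methyl, so the C5 methyl and the C10 oxygen should end up cis; C1 is set by suprafacial delivery of the enol proton on the same face, which gives the cis-fused dihydrobenzofuran. The step needs chemoselectivity over Stetter addition to the chalcone and over aldehyde self-condensation; the chalcone is present as its electron-rich 2′-phenoxide, a poor and geometrically unreachable acceptor, and high dilution favours the intramolecular path.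

Step 15
Reactants: 21 pentacyclic C9 ketone
Product: 22 CNP0121765.1 (1R,4R,5R,6S,7R,10S)
Conditions: SeO2 (2 equiv), 1,4-dioxane/H2O (30:1), 90 °C
Reagents that add atoms: selenium dioxide, O=[Se]=O
Why: Riley oxidation: the C9 ketone can enolize only toward C8 (C10 is quaternary and the chalcone carbonyl has no enolizable hydrogen), so the C8 methylene should be oxidized to the 8,9-dione with all stereocentres untouched.

Compound list
1 | 2-methylcyclohex-2-en-1-one | CC1=CCCCC1=O | starting material
2 | 3-bromo-2-methylprop-1-ene | C=C(C)CBr | starting material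
3 | dimethylaluminium (3R)-2,3-dimethylcyclohex-1-en-1-olate | CC1=C(O[Al](C)C)CCC[C@H]1C | intermediate (not isolated)
4 | (2S,3R)-2,3-dimethyl-2-(2-methylprop-2-en-1-yl)cyclohexan-1-one | C=C(C)C[C@@]1(C)[C@H](C)CCCC1=O | intermediate
5 | (2R,3R)-2,3-dimethyl-2-(2-methylprop-1-en-1-yl)cyclohexan-1-one | CC(C)=C[C@@]1(C)[C@H](C)CCCC1=O | intermediate
6 | (1S,2R,3R)-2,3-dimethyl-2-(2-methylprop-1-en-1-yl)cyclohexan-1-ol (OH cis to the C5 methyl) | CC(C)=C[C@@]1(C)[C@H](C)CCC[C@@H]1O | intermediate
7 | (1S,2R,3R)-2,3-dimethyl-2-(2-methylprop-1-en-1-yl)cyclohexyl 2-[2-(4-methylphenyl)sulfonylhydrazinylidene]acetate | CC(C)=C[C@@]1(C)[C@H](C)CCC[C@@H]1OC(=O)C=NNS(=O)(=O)c1ccc(C)cc1 | intermediate (not isolated)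
8 | (1S,2R,3R)-2,3-dimethyl-2-(2-methylprop-1-en-1-yl)cyclohexyl 2-diazoacetate | CC(C)=C[C@@]1(C)[C@H](C)CCC[C@@H]1OC(=O)C=[N+]=[N-] | intermediate
9 | 9-oxa-aristolan-8-one: tricyclic δ-lactone, 4R,5R,6S,7R,10S, lactone trans-fused to ring A, cis-fused gem-dimethylcyclopropane anti to the C5 methyl | O=C1[C@@H]2[C@@H](C2(C)C)[C@@]3(C)[C@H](C)CCC[C@@H]3O1 | intermediate
10 | 9-oxa-aristolan-8-ol: the lactol of 9, 4R,5R,6S,7R,10S, mixture at C8 | OC1[C@@H]2[C@@H](C2(C)C)[C@@]3(C)[C@H](C)CCC[C@@H]3O1 | intermediate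
11 | (1S,2R,3R)-2-[(1S,3S)-3-(2-methoxyethenyl)-2,2-dimethylcyclopropyl]-2,3-dimethylcyclohexan-1-ol, E/Z mixture | COC=C[C@@H]1[C@@H](C1(C)C)[C@@]2(C)[C@H](C)CCC[C@@H]2O | intermediate
12 | (1S,2R,3R)-2-{(1S,3R)-3-[(1,3-dithian-2-yl)methyl]-2,2-dimethylcyclopropyl}-2,3-dimethylcyclohexan-1-ol | C1CSC(SC1)C[C@@H]2[C@@H](C2(C)C)[C@@]3(C)[C@H](C)CCC[C@@H]3O | intermediate
13 | (2R,3R)-2-{(1S,3R)-3-[(1,3-dithian-2-yl)methyl]-2,2-dimethylcyclopropyl}-2,3-dimethylcyclohexan-1-one | C1CSC(SC1)C[C@@H]2[C@@H](C2(C)C)[C@@]3(C)[C@H](C)CCCC3=O | intermediate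
14 | lithium (5R,6R)-6-{(1S,3R)-3-[(1,3-dithian-2-yl)methyl]-2,2-dimethylcyclopropyl}-5,6-dimethylcyclohex-1-en-1-olate | [Li+].C1CSC(SC1)C[C@@H]2[C@@H](C2(C)C)[C@@]3(C)[C@H](C)CCC=C3[O-] | intermediate (not isolated)
15 | (2R,3R)-6-chloro-2-{(1S,3R)-3-[(1,3-dithian-2-yl)methyl]-2,2-dimethylcyclopropyl}-2,3-dimethylcyclohexan-1-one, both epimers at the chlorine-bearing carbon | C1CSC(SC1)C[C@@H]2[C@@H](C2(C)C)[C@@]3(C)[C@H](C)CCC(Cl)C3=O | intermediate
16 | 1-(2,6-dihydroxy-4-methoxyphenyl)ethan-1-one | CC(=O)c1c(O)cc(OC)cc1O | starting material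
17 | 1-[(3R,4R)-4-{(1S,3R)-3-[(1,3-dithian-2-yl)methyl]-2,2-dimethylcyclopropyl}-7-hydroxy-9-methoxy-3,4-dimethyl-1,2,3,4-tetrahydrodibenzo[b,d]furan-6-yl]ethan-1-one | CC(=O)c1c(O)cc(OC)c2c1oc1c2CC[C@@H](C)[C@]1(C)[C@H]3[C@@H](CC4SCCCS4)C3(C)C | intermediate
18 | 4-methoxybenzaldehyde | COc1ccc(C=O)cc1 | starting material
19 | (E)-1-[(3R,4R)-4-{(1S,3R)-3-[(1,3-dithian-2-yl)methyl]-2,2-dimethylcyclopropyl}-7-hydroxy-9-methoxy-3,4-dimethyl-1,2,3,4-tetrahydrodibenzo[b,d]furan-6-yl]-3-(4-methoxyphenyl)prop-2-en-1-one | COc1ccc(/C=C/C(=O)c2c(O)cc(OC)c3c2oc2c3CC[C@@H](C)[C@]2(C)[C@H]4[C@@H](CC5SCCCS5)C4(C)C)cc1 | intermediate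
20 | 2-[(1R,3S)-3-{(3R,4R)-7-hydroxy-9-methoxy-6-[(E)-3-(4-methoxyphenyl)prop-2-enoyl]-3,4-dimethyl-1,2,3,4-tetrahydrodibenzo[b,d]furan-4-yl}-2,2-dimethylcyclopropyl]acetaldehyde | COc1ccc(/C=C/C(=O)c2c(O)cc(OC)c3c2oc2c3CC[C@@H](C)[C@]2(C)[C@H]4[C@@H](CC=O)C4(C)C)cc1 | intermediate
21 | 8-deoxo analogue of the target: pentacyclic C9 ketone with C8 = CH2, 1R,4R,5R,6S,7R,10S, cis-fused dihydrobenzofuran, C5 methyl and C10 oxygen cis | COc1ccc(/C=C/C(=O)c2c(O)cc(OC)c3c2O[C@]24C(=O)C[C@@H]5[C@@H](C5(C)C)[C@@]2(C)[C@H](C)CC[C@H]34)cc1 | intermediate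
22 | CNP0121765.1, the aristolane-8,9-dione chalcone hybrid, 1R,4R,5R,6S,7R,10S | COc1ccc(/C=C/C(=O)c2c(O)cc(OC)c3c2O[C@]24C(=O)C(=O)[C@@H]5[C@@H](C5(C)C)[C@@]2(C)[C@H](C)CC[C@H]34)cc1 | target

Total step count: 15. Longest linear sequence: 15 steps (1 to 22); 2, 16 and 18 are purchased.

Steps most likely to fail

Step 14. The bulky carbene-bound acyl anion equivalent may be unable to engage the tetrasubstituted, electron-rich C10=C1 bond next to quaternary C5, so that acyloin or aldol self-condensation of the aldehyde, or slow Stetter addition, consumes the material. The fallback replaces the acyl anion by an acyl radical and sets out from 20: Pinnick oxidation (NaClO2, NaH2PO4, 2-methylbut-2-ene, tBuOH/H2O) should give the carboxylic acid F1, which PhSeSePh/Bu3P (CH2Cl2) converts into the Se-phenyl selenoester F2. Slow addition of Bu3SnH/AIBN (benzene, 80 °C, 0.005 M) then generates the C9 acyl radical, a small nucleophile with an early transition state that should add 6-exo-trig to C10. The benzylic C1 radical takes hydrogen from the stannane on the face that gives the cis ring fusion, and the route is rejoined at 21.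

Step 11. Friedel–Crafts attack at the ring carbon flanked by OH and OMe may be slower than O-alkylation, loss of HCl from the chloro ketone or acid-induced opening of the gem-dimethylcyclopropane. The fallback replaces the Friedel–Crafts alkylation by a palladium enolate arylation and sets out from 13 and 16: bromination of 16 (NBS, MeCN, 0 °C) gives 1-(3-bromo-2,6-dihydroxy-4-methoxyphenyl)ethan-1-one F3. One-pot enolate arylation of 13 with F3 (Pd2(dba)3, a bulky dialkylbiarylphosphine, NaOtBu 4 equiv, toluene, 80 °C; the two phenoxides keep the aryl methyl ketone from enolizing) should give the 6-aryl ketone F4. TFA in CH2Cl2 dehydrates its cyclic hemiketal to the benzofuran, and the route is rejoined at 17.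

Step 15. Under hot, weakly acidic selenous acid the free 2′-hydroxychalcone may close to the flavanone and be dehydrogenated, or the hindered C8 methylene may be oxidized too slowly. The fallback replaces the Riley oxidation by enolate oxygenation and sets out from 21: KN(SiMe3)2 (2.2 equiv, THF, −78 °C; phenoxide first, then the C8 enolate) and 2-(benzenesulfonyl)-3-phenyloxaziridine should give the 8-hydroxy ketone F5. Dess–Martin periodinane (NaHCO3, CH2Cl2) oxidizes F5 to the dione, arriving at 22.

Further compounds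
F1 | step 14 | 2-[(1R,3S)-3-{(3R,4R)-7-hydroxy-9-methoxy-6-[(E)-3-(4-methoxyphenyl)prop-2-enoyl]-3,4-dimethyl-1,2,3,4-tetrahydrodibenzo[b,d]furan-4-yl}-2,2-dimethylcyclopropyl]acetic acid | COc1ccc(/C=C/C(=O)c2c(O)cc(OC)c3c2oc2c3CC[C@@H](C)[C@]2(C)[C@H]4[C@@H](CC(O)=O)C4(C)C)cc1
F2 | step 14 | Se-phenyl selenoester of F1 | COc1ccc(/C=C/C(=O)c2c(O)cc(OC)c3c2oc2c3CC[C@@H](C)[C@]2(C)[C@H]4[C@@H](CC(=O)[Se]c5ccccc5)C4(C)C)cc1
F3 | step 11 | 1-(3-bromo-2,6-dihydroxy-4-methoxyphenyl)ethan-1-one | CC(=O)c1c(O)cc(OC)c(Br)c1O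
F4 | step 11 | (2R,3R)-6-(3-acetyl-2,4-dihydroxy-6-methoxyphenyl)-2-{(1S,3R)-3-[(1,3-dithian-2-yl)methyl]-2,2-dimethylcyclopropyl}-2,3-dimethylcyclohexan-1-one, epimers at the aryl-bearing carbon | C1CSC(SC1)C[C@@H]2[C@@H](C2(C)C)[C@@]3(C)[C@H](C)CCC(c4c(O)c(C(C)=O)c(O)cc4OC)C3=O
F5 | step 15 | 8-hydroxy derivative of 21 (α-hydroxy ketone, mixture at C8) | COc1ccc(/C=C/C(=O)c2c(O)cc(OC)c3c2O[C@]24C(=O)C(O)[C@@H]5[C@@H](C5(C)C)[C@@]2(C)[C@H](C)CC[C@H]34)cc1
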